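The route cuts the quinone ring of the naphthazarin (C1, C2, C3, C4, C4a, C8a), which bears its only carbon substituent at C2 and is fused at C4a–C8a to a benzene ring oxygenated at C5 and C8. A Dötz benzannulation forms this ring in one operation (C4–C3, C2–C1, C1–C8a) from a zerovalent chromium aryl(methoxy)carbene, one CO ligand and a terminal alkyne. The alkyne already carries the complete side chain: the (R)-carbinol (R)-2-methylbutanoate, the E-alkene and the silylated tertiary alcohol. The aryl oxygens are carried as methoxymethyl ethers rather than methyl ethers, so that after oxidation to the quinone one mild acid treatment releases the target.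

Key step: step 8

Remark: the target naphthazarin is drawn as the 1,4-dione tautomer with the side chain on the quinone ring (its two rings interconvert by proton shift, so only the relative placement of side chain and oxygens matters), and (R)-2-methylbutanoic acid is taken as a purchased, enantiopure starting material.

Step 1
Reactants: 1 hydroquinone (benzene-1,4-diol)
Product: 2 1,4-bis(methoxymethoxy)benzene
Conditions: NaH, MOMCl, DMF, 0 °C to rt
Reagents that add atoms: chloromethyl methyl ether, COCCl
Why: Williamson-type O-alkylation of the hydroquinone dianion with the reactive α-chloro ether gives the bis-acetal, chosen because it directs the later ortho-lithiation and is removed at the end by mild acid.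

Step 2
Reactants: 2 1,4-bis(methoxymethoxy)benzene; 3 hexacarbonylchromium
Product: 6 pentacarbonyl{[2,5-bis(methoxymethoxy)phenyl](methoxy)methylidene}chromium, via 2-lithio-1,4-bis(methoxymethoxy)benzene 4 (not isolated), via lithium acylchromate 5 (not isolated)
Conditions: n-BuLi, THF, 0 °C; add to Cr(CO)6, THF, 0 °C to rt; evaporate; Me3OBF4, CH2Cl2, 0 °C
Reagents that add atoms: trimethyloxonium tetrafluoroborate, C[O+](C)C.F[B-](F)(F)F
Why: Fischer carbene synthesis, in which the methoxymethoxy group directs ortho-lithiation to one of four equivalent positions, the aryllithium adds to a carbonyl ligand of Cr(CO)6 to give the acylchromate, and the hard oxonium salt methylates its oxygen to give the zerovalent chromium methoxycarbene.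

Step 3
Reactants: 7 2-methylbut-3-en-2-ol
Product: 8 triethyl[(2-methylbut-3-en-2-yl)oxy]silane
Conditions: Et3SiOTf, 2,6-lutidine, CH2Cl2, −78 to 0 °C
Reagents that add atoms: triethylsilyl trifluoromethanesulfonate, CC[Si](CC)(CC)OS(=O)(=O)C(F)(F)F
Why: Silylation of the hindered tertiary alcohol with the silyl triflate and a non-nucleophilic base masks the hydroxyl for the Grignard, carbodiimide and chromium steps and makes the small intermediates lipophilic and non-volatile.

Step 4
Reactants: 8 triethyl[(2-methylbut-3-en-2-yl)oxy]silane
Product: 9 (2E)-4-methyl-4-(triethylsilyloxy)pent-2-enal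
Conditions: (E)-crotonaldehyde (5 equiv), second-generation Hoveyda–Grubbs catalyst RuCl2[1,3-bis(2,4,6-trimethylphenyl)imidazolidin-2-ylidene](=CH-C6H4-2-O-i-Pr) (5 mol %), CH2Cl2, 40 °C
Reagents that add atoms: (E)-but-2-enal (crotonaldehyde), C/C=C/C=O
Why: Olefin cross-metathesis between the hindered allylic ether, which does not homodimerise, and an excess of the electron-poor enal crotonaldehyde (a less volatile and less polymerisation-prone partner than acrolein, releasing propene) should give the conjugated enal as the thermodynamically favoured E isomer.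

Step 5
Reactants: 9 (2E)-4-methyl-4-(triethylsilyloxy)pent-2-enal
Product: 10 (4E)-6-methyl-6-(triethylsilyloxy)hept-4-en-1-yn-3-ol (racemic)
Conditions: HC≡CMgBr, THF, −78 to 0 °C; aq. NH4Cl
Reagents that add atoms: ethynylmagnesium bromide, C#C[Mg]Br
Why: Grignard addition of the acetylide to the enal carbonyl at low temperature goes 1,2 and gives the racemic alkenyl alkynyl carbinol without touching the silyl ether or the alkene.

Step 6
Reactants: 10 (4E)-6-methyl-6-(triethylsilyloxy)hept-4-en-1-yn-3-ol (racemic)
Product: 11 (3R,4E)-6-methyl-6-(triethylsilyloxy)hept-4-en-1-yn-3-ol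
Conditions: Amano lipase PS (Burkholderia cepacia), vinyl acetate, hexane, 30 °C, stopped near 55% conversion (chiral GC)
Reagents that add atoms: none
Why: Lipase-catalysed kinetic resolution by irreversible transesterification, in which the empirical size rule for lipases (slim ethynyl as the medium group, branched alkenyl chain as the large group) predicts fast acetylation of the (S)-alcohol, so the (R)-alcohol should remain and gain enantiomeric purity as the reaction is run past half conversion; its absolute configuration should be confirmed by Mosher (MTPA) ester analysis before use.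

Step 7
Reactants: 11 (3R,4E)-6-methyl-6-(triethylsilyloxy)hept-4-en-1-yn-3-ol; 12 (R)-2-methylbutanoic acid
Product: 13 (3R,4E)-6-methyl-6-(triethylsilyloxy)hept-4-en-1-yn-3-yl (2R)-2-methylbutanoate
Conditions: DCC, DMAP (cat.), CH2Cl2, 0 °C to rt
Reagents that add atoms: none
Why: Steglich esterification acylates the carbinol oxygen without breaking its C–O bond, so the (R)-configuration is retained, and carbodiimide activation with only catalytic DMAP at 0 °C avoids the ketene pathway that would epimerise the α-centre of the acid.

Step 8
Reactants: 6 pentacarbonyl{[2,5-bis(methoxymethoxy)phenyl](methoxy)methylidene}chromium; 13 (3R,4E)-6-methyl-6-(triethylsilyloxy)hept-4-en-1-yn-3-yl (2R)-2-methylbutanoate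
Product: 15 (1R,2E)-1-[1-hydroxy-4-methoxy-5,8-bis(methoxymethoxy)naphthalen-2-yl]-4-methyl-4-(triethylsilyloxy)pent-2-en-1-yl (2R)-2-methylbutanoate, via tricarbonylchromium naphthol complex 14 (not isolated)
Conditions: 6 (1.3 equiv), degassed THF (0.05 M), 55 °C, Ar; then air, Et2O, rt; short silica pad, used at once
Reagents that add atoms: none
Why: Dötz benzannulation: thermal loss of one CO from the zerovalent chromium carbene (the ortho methoxymethoxy oxygen can occupy the vacated site) lets the alkyne bind and insert into Cr=C with its unsubstituted carbon joining the carbene carbon (C4–C3); CO insertion then gives the η4-vinylketene (C2–C1), which closes the six-membered ring by a thermal 6π electrocyclisation onto C6 of the aryl group, its only free ortho carbon (C1–C8a), and tautomerises to the naphthol held on Cr(CO)3. The closest known reaction type is the benzannulation of (2-alkoxyaryl)(methoxy)carbene chromium complexes with terminal alkynes carrying a propargylic oxygen substituent, which gives 2-substituted 4-methoxy-1-naphthols. No stereocentre is created: the propargylic (R)-centre, the α-centre of the ester and the E-alkene are spectators under neutral conditions at 55 °C, and the planar chirality of the arene complex is erased on demetalation. The step needs regioselectivity (substituted alkyne carbon next to the CO-derived carbon), which the steric bias of a terminal alkyne secures and which is in any case without consequence once the naphthazarin tautomerises. It also needs chemoselectivity for CO insertion and phenol formation over indene, furan and cyclobutenone pathways, which a methoxy carbene, THF as donor solvent and moderate dilution favour. Brief exposure to air releases the naphthol, and any of it that is oxidised further only anticipates step 9.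

Step 9
Reactants: 15 (1R,2E)-1-[1-hydroxy-4-methoxy-5,8-bis(methoxymethoxy)naphthalen-2-yl]-4-methyl-4-(triethylsilyloxy)pent-2-en-1-yl (2R)-2-methylbutanoate
Product: 16 (1R,2E)-1-[5,8-bis(methoxymethoxy)-1,4-dioxo-1,4-dihydronaphthalen-2-yl]-4-methyl-4-(triethylsilyloxy)pent-2-en-1-yl (2R)-2-methylbutanoate
Conditions: (NH4)2Ce(NO3)6 (2.2 equiv), MeCN/H2O, 0 °C, 10 min
Reagents that add atoms: water, O
Why: Oxidative demethylation of the p-methoxynaphthol ring by tetravalent cerium (two-electron oxidation, attack of water at C4, loss of methanol) gives the quinone, the free naphthol ring being far more easily oxidised than the bis-acetal ring; partial loss of the acid-labile groups here would be harmless, since step 10 removes them all.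

Step 10
Reactants: 16 (1R,2E)-1-[5,8-bis(methoxymethoxy)-1,4-dioxo-1,4-dihydronaphthalen-2-yl]-4-methyl-4-(triethylsilyloxy)pent-2-en-1-yl (2R)-2-methylbutanoate
Product: 17 (1R,2E)-1-(5,8-dihydroxy-1,4-dioxo-1,4-dihydronaphthalen-2-yl)-4-hydroxy-4-methylpent-2-en-1-yl (2R)-2-methylbutanoate (target)
Conditions: 2 M aq. HCl/THF (1:3), 0 °C to rt
Reagents that add atoms: none
Why: Acid-catalysed hydrolysis of the two aryl methoxymethyl acetals, eased by hydrogen bonding of the emerging peri phenols to the quinone carbonyls, and of the tertiary triethylsilyl ether should give the naphthazarin, with water returning any allylic cation to the tertiary alcohol and with the carboxylic ester and both stereocentres untouched in dilute aqueous acid.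

Compound list
1 | hydroquinone (benzene-1,4-diol) | Oc1ccc(O)cc1 | starting material
2 | 1,4-bis(methoxymethoxy)benzene | COCOc1ccc(OCOC)cc1 | intermediate
3 | hexacarbonylchromium | O=C=[Cr](=C=O)(=C=O)(=C=O)(=C=O)=C=O | starting material
4 | 2-lithio-1,4-bis(methoxymethoxy)benzene | [Li]c1cc(OCOC)ccc1OCOC | intermediate
5 | lithium pentacarbonyl{[2,5-bis(methoxymethoxy)phenyl](oxido)methylidene}chromate (lithium acylchromate) | [Li+].[O-]C(c1cc(OCOC)ccc1OCOC)=[Cr](=C=O)(=C=O)(=C=O)(=C=O)=C=O | intermediate
6 | pentacarbonyl{[2,5-bis(methoxymethoxy)phenyl](methoxy)methylidene}chromium | COC(c1cc(OCOC)ccc1OCOC)=[Cr](=C=O)(=C=O)(=C=O)(=C=O)=C=O | intermediate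
7 | 2-methylbut-3-en-2-ol | C=CC(C)(C)O | starting material
8 | triethyl[(2-methylbut-3-en-2-yl)oxy]silane | C=CC(C)(C)O[Si](CC)(CC)CC | intermediate
9 | (2E)-4-methyl-4-(triethylsilyloxy)pent-2-enal | O=C/C=C/C(C)(C)O[Si](CC)(CC)CC | intermediate
10 | (4E)-6-methyl-6-(triethylsilyloxy)hept-4-en-1-yn-3-ol, racemic | C#CC(O)/C=C/C(C)(C)O[Si](CC)(CC)CC | intermediate
11 | (3R,4E)-6-methyl-6-(triethylsilyloxy)hept-4-en-1-yn-3-ol | O[C@H](/C=C/C(C)(C)O[Si](CC)(CC)CC)C#C | intermediate
12 | (R)-2-methylbutanoic acid | CC[C@@H](C)C(=O)O | starting material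
13 | (3R,4E)-6-methyl-6-(triethylsilyloxy)hept-4-en-1-yn-3-yl (2R)-2-methylbutanoate | CC[C@@H](C)C(=O)O[C@H](/C=C/C(C)(C)O[Si](CC)(CC)CC)C#C | intermediate
14 | tricarbonylchromium complex of naphthol 15 (Cr(CO)3 η6-bound to the newly formed ring) | CC[C@@H](C)C(=O)O[C@H](/C=C/C(C)(C)O[Si](CC)(CC)CC)c1cc(OC)c2c(OCOC)ccc(OCOC)c2c1O.O=C=[Cr](=C=O)=C=O | intermediate
15 | (1R,2E)-1-[1-hydroxy-4-methoxy-5,8-bis(methoxymethoxy)naphthalen-2-yl]-4-methyl-4-(triethylsilyloxy)pent-2-en-1-yl (2R)-2-methylbutanoate | CC[C@@H](C)C(=O)O[C@H](/C=C/C(C)(C)O[Si](CC)(CC)CC)c1cc(OC)c2c(OCOC)ccc(OCOC)c2c1O | intermediate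
16 | (1R,2E)-1-[5,8-bis(methoxymethoxy)-1,4-dioxo-1,4-dihydronaphthalen-2-yl]-4-methyl-4-(triethylsilyloxy)pent-2-en-1-yl (2R)-2-methylbutanoate | CC[C@@H](C)C(=O)O[C@H](/C=C/C(C)(C)O[Si](CC)(CC)CC)C1=CC(=O)c2c(OCOC)ccc(OCOC)c2C1=O | intermediate
17 | (1R,2E)-1-(5,8-dihydroxy-1,4-dioxo-1,4-dihydronaphthalen-2-yl)-4-hydroxy-4-methylpent-2-en-1-yl (2R)-2-methylbutanoate | CC[C@@H](C)C(=O)O[C@H](/C=C/C(C)(C)O)C1=CC(=O)c2c(O)ccc(O)c2C1=O | target

Total step count: 10. Longest linear sequence: 8 steps (steps 3 to 10, from 7); the carbene branch (steps 1 and 2) joins at step 8.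

Steps most likely to fail

1. Step 8 (benzannulation). The vinylcarbene or vinylketene stage may be diverted (cyclisation without CO insertion, furan or cyclobutenone formation, oligomerisation of the terminal alkyne). The propargylic carboxylate may also ionise, either at chromium or through an ortho-quinone methide once the neighbouring naphthol has formed. The fallback carries the carbinol oxygen through the annulation as a silyl ether, a propargylic substituent that this benzannulation is known to tolerate, and acylates last; it sets out from 11 (with 6) and returns at 17. Silylation of 11 (Et3SiCl, imidazole, DMF, 0 °C) gives triethyl{[(3R,4E)-6-methyl-6-(triethylsilyloxy)hept-4-en-1-yn-3-yl]oxy}silane F1. Heating F1 with 6 under the conditions of step 8 should give the tricarbonylchromium naphthol complex F2 and, after demetalation in air, 4-methoxy-5,8-bis(methoxymethoxy)-2-[(1R,2E)-4-methyl-1,4-bis(triethylsilyloxy)pent-2-en-1-yl]naphthalen-1-ol F3. Oxidation with (NH4)2Ce(NO3)6 (MeCN/H2O, 0 °C) then gives 5,8-bis(methoxymethoxy)-2-[(1R,2E)-4-methyl-1,4-bis(triethylsilyloxy)pent-2-en-1-yl]naphthalene-1,4-dione F4. Treatment with 2 M aq. HCl/THF removes both acetals and both silyl groups to give 5,8-dihydroxy-2-[(1R,2E)-1,4-dihydroxy-4-methylpent-2-en-1-yl]naphthalene-1,4-dione F5. Steglich acylation with 12 (DCC, catalytic DMAP, CH2Cl2, 0 °C) then gives 17. This is the standard way to esterify the side-chain carbinol of hydroxyalkyl naphthazarins: the chelated peri phenols are poor nucleophiles and the tertiary alcohol is too hindered to react.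

2. Step 6 (lipase resolution). The enzyme may discriminate poorly between the ethynyl and alkenyl flanks, or acylate the hindered carbinol too slowly, so that the recovered alcohol is not enantiopure at a useful conversion. The fallback replaces resolution by reagent-controlled reduction, setting out from 10 and returning at 11. Racemic 10 is oxidised with MnO2 (CH2Cl2, rt) to (4E)-6-methyl-6-(triethylsilyloxy)hept-4-en-1-yn-3-one F6, which is used at once. Midland reduction with B-isopinocampheyl-9-borabicyclo[3.3.1]nonane made from (+)-α-pinene (concentrated THF, rt) delivers (R)-1-alkyn-3-ols from 1-alkyn-3-ones, with the ethynyl group as the small substituent, and should therefore give 11.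

3. Step 10 (global deprotection). Once the silyl group is lost, the tertiary allylic alcohol may ionise in acid before the second acetal has left, leading to allylic transposition, chloride capture or elimination to a diene. The fallback avoids Brønsted acid on the free alcohol, setting out from 16 and returning at 17. MgBr2·OEt2 (Et2O/CH2Cl2, 0 °C to rt) should cleave the two peri methoxymethyl ethers by chelation to the quinone carbonyls and leave the silyl ether, giving (1R,2E)-1-(5,8-dihydroxy-1,4-dioxo-1,4-dihydronaphthalen-2-yl)-4-methyl-4-(triethylsilyloxy)pent-2-en-1-yl (2R)-2-methylbutanoate F7. HF·pyridine buffered with extra pyridine (THF, 0 °C) then removes the triethylsilyl group to give 17.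

Further compounds
F1 | step 8 | triethyl{[(3R,4E)-6-methyl-6-(triethylsilyloxy)hept-4-en-1-yn-3-yl]oxy}silane | CC[Si](CC)(CC)O[C@H](/C=C/C(C)(C)O[Si](CC)(CC)CC)C#C
F2 | step 8 | tricarbonylchromium naphthol complex (Cr(CO)3 η6-bound to the newly formed ring of F3) | CC[Si](CC)(CC)O[C@H](/C=C/C(C)(C)O[Si](CC)(CC)CC)c1cc(OC)c2c(OCOC)ccc(OCOC)c2c1O.O=C=[Cr](=C=O)=C=O
F3 | step 8 | 4-methoxy-5,8-bis(methoxymethoxy)-2-[(1R,2E)-4-methyl-1,4-bis(triethylsilyloxy)pent-2-en-1-yl]naphthalen-1-ol | CC[Si](CC)(CC)O[C@H](/C=C/C(C)(C)O[Si](CC)(CC)CC)c1cc(OC)c2c(OCOC)ccc(OCOC)c2c1O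
F4 | step 8 | 5,8-bis(methoxymethoxy)-2-[(1R,2E)-4-methyl-1,4-bis(triethylsilyloxy)pent-2-en-1-yl]naphthalene-1,4-dione | CC[Si](CC)(CC)O[C@H](/C=C/C(C)(C)O[Si](CC)(CC)CC)C1=CC(=O)c2c(OCOC)ccc(OCOC)c2C1=O
F5 | step 8 | 5,8-dihydroxy-2-[(1R,2E)-1,4-dihydroxy-4-methylpent-2-en-1-yl]naphthalene-1,4-dione | O[C@H](/C=C/C(C)(C)O)C1=CC(=O)c2c(O)ccc(O)c2C1=O
F6 | step 6 | (4E)-6-methyl-6-(triethylsilyloxy)hept-4-en-1-yn-3-one | C#CC(=O)/C=C/C(C)(C)O[Si](CC)(CC)CC
F7 | step 10 | (1R,2E)-1-(5,8-dihydroxy-1,4-dioxo-1,4-dihydronaphthalen-2-yl)-4-methyl-4-(triethylsilyloxy)pent-2-en-1-yl (2R)-2-methylbutanoate | CC[C@@H](C)C(=O)O[C@H](/C=C/C(C)(C)O[Si](CC)(CC)CC)C1=CC(=O)c2c(O)ccc(O)c2C1=O
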